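**Retrosynthetic overview**

1. Target (flavan numbering: O1, C2 aryl, C3 OH, C4 CH2; ring A = benzo ring, ring B = 2-aryl ring) ⇐ bis(benzyl ether) 16 (hydrogenolysis) ⇐ acetate 15 (methanolysis) ⇐ trans-3-acetylflavan 14 (Baeyer–Villiger, C3–C becomes C3–O with retention).
2. Key disconnection: C2–C3 of the pyran ring. Ketone 14 is the cyclised isomer of the acyclic, achiral (E)-enone 12, reached by an acid-catalysed, enantioselective 1,5-hydride transfer/cyclisation that closes the pyran ring and sets C2 and C3 in one redox-neutral operation.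
3. Enabling feature: C4 of the pyran ring is a methylene lying 1,5 to the C2–H of the O1–CH2–ring B ether. C2 is flanked by O1 and the electron-rich 3,4,5-trioxygenated ring B, so this hydrogen can move as hydride to C4 (it becomes one of the two C4 hydrogens) and leave an oxocarbenium ion at C2 for the enol carbon C3.
4. 12 ⇐ salicylaldehyde 7 + benzylic alcohol 10 (Mitsunobu ether, then Wittig); 7 ⇐ bibenzyl 4 (Vilsmeier–Haack formylation, chelation-controlled demethylation); 4 ⇐ phosphonate 1 + aldehyde 2 (Horner–Wadsworth–Emmons, hydrogenation).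
5. Ring order: the three benzene rings are bought; the pyran ring is the only ring made and is closed last, in the key step.

Key step: step 9

Assumption: the IDPi enantiomer that delivers the (2S,3S)-ketone 14 is identified in a trial, and the route is written for it.

**Route**

Step 1
Reactants: 1 diethyl [(3,5-dimethoxyphenyl)methyl]phosphonate; 2 3-(benzyloxy)benzaldehyde
Product: 3 1-(benzyloxy)-3-[(E)-2-(3,5-dimethoxyphenyl)ethenyl]benzene
Conditions: NaH, THF, 0 °C → rt
Reagents that add atoms: none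
Why: Horner–Wadsworth–Emmons olefination of a non-enolisable aryl aldehyde with the benzylic phosphonate anion should give the (E)-stilbene; no stereocentre is formed.

Step 2
Reactants: 3 1-(benzyloxy)-3-[(E)-2-(3,5-dimethoxyphenyl)ethenyl]benzene
Product: 4 1-(benzyloxy)-3-[2-(3,5-dimethoxyphenyl)ethyl]benzene
Conditions: H2 (1 atm), 10% Pd/C, Ph2S (0.01 equiv), EtOAc, rt
Reagents that add atoms: none
Why: Chemoselective heterogeneous hydrogenation: the sulfide-moderated palladium surface should saturate the stilbene double bond while leaving the aryl benzyl ether.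

Step 3
Reactants: 4 1-(benzyloxy)-3-[2-(3,5-dimethoxyphenyl)ethyl]benzene
Product: 6 2-{2-[3-(benzyloxy)phenyl]ethyl}-4,6-dimethoxybenzaldehyde, via iminium salt 5 (not isolated)
Conditions: POCl3, DMF, 0 → 60 °C; then H2O, rt
Reagents that add atoms: N,N-dimethylformamide CN(C)C=O; water O
Why: Vilsmeier–Haack formylation should occur only on the doubly activated 3,5-dimethoxyphenyl ring, at the position ortho to the chain (para to one methoxy, ortho to the other), which is less hindered than the site between the two methoxy groups; hydrolysis of iminium salt 5 releases the aldehyde.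

Step 4
Reactants: 6 2-{2-[3-(benzyloxy)phenyl]ethyl}-4,6-dimethoxybenzaldehyde
Product: 7 2-{2-[3-(benzyloxy)phenyl]ethyl}-6-hydroxy-4-methoxybenzaldehyde
Conditions: MgI2·OEt2, toluene, 80 °C; then 1 M HCl
Reagents that add atoms: none
Why: Chelation-directed ether cleavage: magnesium bridges the formyl oxygen and the ortho methoxy oxygen, so iodide should remove by SN2 only that methyl group and leave the para methoxy group and the remote benzyl ether.

Step 5
Reactants: 8 4-hydroxy-3,5-dimethoxybenzaldehyde (syringaldehyde)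
Product: 9 4-(benzyloxy)-3,5-dimethoxybenzaldehyde
Conditions: BnBr, K2CO3, DMF, 60 °C
Reagents that add atoms: benzyl bromide BrCc1ccccc1
Why: Williamson ether synthesis: SN2 attack of the phenoxide on benzyl bromide protects the 4-hydroxyl group.

Step 6
Reactants: 9 4-(benzyloxy)-3,5-dimethoxybenzaldehyde
Product: 10 [4-(benzyloxy)-3,5-dimethoxyphenyl]methanol
Conditions: NaBH4, MeOH, 0 °C
Reagents that add atoms: none
Why: Borohydride reduction of the aldehyde gives the primary benzylic alcohol needed for the etherification.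

Step 7
Reactants: 7 2-{2-[3-(benzyloxy)phenyl]ethyl}-6-hydroxy-4-methoxybenzaldehyde; 10 [4-(benzyloxy)-3,5-dimethoxyphenyl]methanol
Product: 11 2-{[4-(benzyloxy)-3,5-dimethoxyphenyl]methoxy}-6-{2-[3-(benzyloxy)phenyl]ethyl}-4-methoxybenzaldehyde
Conditions: PPh3, DIAD, THF, 0 °C → rt
Reagents that add atoms: none
Why: Mitsunobu etherification: the acidic, hydrogen-bonded salicylaldehyde hydroxyl should be alkylated by the alkoxyphosphonium ion of the primary benzylic alcohol under neutral conditions that leave the aldehyde untouched.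

Step 8
Reactants: 11 2-{[4-(benzyloxy)-3,5-dimethoxyphenyl]methoxy}-6-{2-[3-(benzyloxy)phenyl]ethyl}-4-methoxybenzaldehyde
Product: 12 (3E)-4-(2-{[4-(benzyloxy)-3,5-dimethoxyphenyl]methoxy}-6-{2-[3-(benzyloxy)phenyl]ethyl}-4-methoxyphenyl)but-3-en-2-one
Conditions: Ph3P=CHC(O)CH3, toluene, 110 °C
Reagents that add atoms: 1-(triphenylphosphoranylidene)propan-2-one CC(=O)C=P(c1ccccc1)(c1ccccc1)c1ccccc1
Why: Wittig olefination with a keto-stabilised ylide should give the (E)-enone selectively, the non-enolisable aldehyde having no competing pathway.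

Step 9
Reactants: 12 (3E)-4-(2-{[4-(benzyloxy)-3,5-dimethoxyphenyl]methoxy}-6-{2-[3-(benzyloxy)phenyl]ethyl}-4-methoxyphenyl)but-3-en-2-one
Product: 14 1-[(2S,3S)-2-[4-(benzyloxy)-3,5-dimethoxyphenyl]-5-{2-[3-(benzyloxy)phenyl]ethyl}-7-methoxy-3,4-dihydro-2H-chromen-3-yl]ethan-1-one, via oxocarbenium enol cation 13 (not isolated)
Conditions: IDPi (chiral BINOL-derived imidodiphosphorimidate Brønsted acid, 5 mol%, enantiomer giving the (2S,3S)-ketone), 5 Å MS, CHCl3, 25 → 40 °C
Reagents that add atoms: none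
Why: Proposed new method: protonation of the enone carbonyl by the confined chiral acid turns C4 into a hydride acceptor, the C2–H bond of the aryl benzyl ether (alpha to O1 and benzylic to ring B) delivers hydride to C4 through a six-membered 1,5-transfer, and the oxocarbenium ion 13 thus formed is captured at C2 by the enol carbon C3, which forms the C2–C3 bond and returns the proton. The closest known reaction type is the Lewis-acid-catalysed hydride-transfer cyclisation (internal redox, tert-amino effect) of ortho-vinylaryl benzyl ethers carrying doubly activated alkenes to 2-arylchromans, together with its chiral phosphoric acid version in the aniline series; the singly activated enone acceptor and enantiocontrol in the ether series go beyond it. The pyran ring closes in a 6-(enolexo)-endo-trig mode, the enol attacking the O1=C2 oxocarbenium bond that lies inside the new ring. C2 is set in this bond formation inside the contact ion pair of 13 with the chiral IDPi anion, which is hydrogen-bonded to the enol hydroxyl and leaves one face of the (E)-oxocarbenium open; C3 is set trans to the aryl group by a chair-like transition state with the aryl group equatorial and, being alpha to the ketone, can still equilibrate to the diequatorial trans isomer through the enol under the acidic conditions without loss at C2. The step needs hydride donation from C2–H and not from the benzylic CH2 of the bibenzyl chain, which the substrate secures because only C2–H is flanked by oxygen and an electron-rich ring, whereas both ring A oxygens are meta to C5 and cannot stabilise a cation at its benzylic carbon; C- over O-attack of the enol is secured by the six- versus eight-membered ring size.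

Step 10
Reactants: 14 1-[(2S,3S)-2-[4-(benzyloxy)-3,5-dimethoxyphenyl]-5-{2-[3-(benzyloxy)phenyl]ethyl}-7-methoxy-3,4-dihydro-2H-chromen-3-yl]ethan-1-one
Product: 15 (2R,3S)-2-[4-(benzyloxy)-3,5-dimethoxyphenyl]-5-{2-[3-(benzyloxy)phenyl]ethyl}-7-methoxy-3,4-dihydro-2H-chromen-3-yl acetate
Conditions: mCPBA, CH2Cl2, 0 °C → rt
Reagents that add atoms: 3-chloroperoxybenzoic acid OOC(=O)c1cccc(Cl)c1
Why: Baeyer–Villiger oxidation: in the Criegee adduct the secondary C3 should migrate in preference to methyl and with retention of configuration, so the C3–acetyl bond becomes the C3–O bond of the trans acetate without touching C2.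

Step 11
Reactants: 15 (2R,3S)-2-[4-(benzyloxy)-3,5-dimethoxyphenyl]-5-{2-[3-(benzyloxy)phenyl]ethyl}-7-methoxy-3,4-dihydro-2H-chromen-3-yl acetate
Product: 16 (2R,3S)-2-[4-(benzyloxy)-3,5-dimethoxyphenyl]-5-{2-[3-(benzyloxy)phenyl]ethyl}-7-methoxy-3,4-dihydro-2H-chromen-3-ol
Conditions: K2CO3 (0.2 equiv), MeOH/THF, rt
Reagents that add atoms: none
Why: Base-catalysed transesterification with methanol should remove the acetate; with the ketone gone, no carbanion can form next to C2 or C3 and both stereocentres persist.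

Step 12
Reactants: 16 (2R,3S)-2-[4-(benzyloxy)-3,5-dimethoxyphenyl]-5-{2-[3-(benzyloxy)phenyl]ethyl}-7-methoxy-3,4-dihydro-2H-chromen-3-ol
Product: 17 (2R,3S)-2-(4-hydroxy-3,5-dimethoxyphenyl)-5-[2-(3-hydroxyphenyl)ethyl]-7-methoxy-3,4-dihydro-2H-chromen-3-ol
Conditions: H2 (1 atm), 20% Pd(OH)2/C, EtOAc/MeOH, rt
Reagents that add atoms: none
Why: Catalytic hydrogenolysis should cleave the two aryl benzyl ethers, while the cyclic C2–O1 benzylic ether, a secondary alkyl aryl ether held in the ring, is cleaved far more slowly, as is usual for benzyl-protected flavan-3-ols.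

**Compound list**

1 | diethyl [(3,5-dimethoxyphenyl)methyl]phosphonate | CCOP(=O)(Cc1cc(OC)cc(OC)c1)OCC | starting material
2 | 3-(benzyloxy)benzaldehyde | O=Cc1cccc(OCc2ccccc2)c1 | starting material
3 | 1-(benzyloxy)-3-[(E)-2-(3,5-dimethoxyphenyl)ethenyl]benzene | COc1cc(/C=C/c2cccc(OCc3ccccc3)c2)cc(OC)c1 | intermediate
4 | 1-(benzyloxy)-3-[2-(3,5-dimethoxyphenyl)ethyl]benzene | COc1cc(CCc2cccc(OCc3ccccc3)c2)cc(OC)c1 | intermediate
5 | N-[(2-{2-[3-(benzyloxy)phenyl]ethyl}-4,6-dimethoxyphenyl)methylidene]-N-methylmethanaminium dichlorophosphate (iminium salt) | COc1cc(CCc2cccc(OCc3ccccc3)c2)c(C=[N+](C)C)c(OC)c1.[O-]P(=O)(Cl)Cl | intermediate (not isolated)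
6 | 2-{2-[3-(benzyloxy)phenyl]ethyl}-4,6-dimethoxybenzaldehyde | COc1cc(CCc2cccc(OCc3ccccc3)c2)c(C=O)c(OC)c1 | intermediate
7 | 2-{2-[3-(benzyloxy)phenyl]ethyl}-6-hydroxy-4-methoxybenzaldehyde | COc1cc(O)c(C=O)c(CCc2cccc(OCc3ccccc3)c2)c1 | intermediate
8 | 4-hydroxy-3,5-dimethoxybenzaldehyde (syringaldehyde) | COc1cc(C=O)cc(OC)c1O | starting material
9 | 4-(benzyloxy)-3,5-dimethoxybenzaldehyde | COc1cc(C=O)cc(OC)c1OCc1ccccc1 | intermediate
10 | [4-(benzyloxy)-3,5-dimethoxyphenyl]methanol | COc1cc(CO)cc(OC)c1OCc1ccccc1 | intermediate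
11 | 2-{[4-(benzyloxy)-3,5-dimethoxyphenyl]methoxy}-6-{2-[3-(benzyloxy)phenyl]ethyl}-4-methoxybenzaldehyde | COc1cc(OCc2cc(OC)c(OCc3ccccc3)c(OC)c2)c(C=O)c(CCc2cccc(OCc3ccccc3)c2)c1 | intermediate
12 | (3E)-4-(2-{[4-(benzyloxy)-3,5-dimethoxyphenyl]methoxy}-6-{2-[3-(benzyloxy)phenyl]ethyl}-4-methoxyphenyl)but-3-en-2-one | COc1cc(OCc2cc(OC)c(OCc3ccccc3)c(OC)c2)c(/C=C/C(C)=O)c(CCc2cccc(OCc3ccccc3)c2)c1 | intermediate
13 | {[4-(benzyloxy)-3,5-dimethoxyphenyl]methylidene}(3-{2-[3-(benzyloxy)phenyl]ethyl}-2-(3-hydroxybut-2-en-1-yl)-5-methoxyphenyl)oxidanium, the oxocarbenium enol cation paired with the IDPi anion (cation shown) | COc1cc([O+]=Cc2cc(OC)c(OCc3ccccc3)c(OC)c2)c(CC=C(C)O)c(CCc2cccc(OCc3ccccc3)c2)c1 | intermediate (not isolated)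
14 | 1-[(2S,3S)-2-[4-(benzyloxy)-3,5-dimethoxyphenyl]-5-{2-[3-(benzyloxy)phenyl]ethyl}-7-methoxy-3,4-dihydro-2H-chromen-3-yl]ethan-1-one (2,3-trans) | COc1cc(CCc2cccc(OCc3ccccc3)c2)c2c(c1)O[C@H](c1cc(OC)c(OCc3ccccc3)c(OC)c1)[C@@H](C(C)=O)C2 | intermediate
15 | (2R,3S)-2-[4-(benzyloxy)-3,5-dimethoxyphenyl]-5-{2-[3-(benzyloxy)phenyl]ethyl}-7-methoxy-3,4-dihydro-2H-chromen-3-yl acetate | COc1cc(CCc2cccc(OCc3ccccc3)c2)c2c(c1)O[C@H](c1cc(OC)c(OCc3ccccc3)c(OC)c1)[C@@H](OC(C)=O)C2 | intermediate
16 | (2R,3S)-2-[4-(benzyloxy)-3,5-dimethoxyphenyl]-5-{2-[3-(benzyloxy)phenyl]ethyl}-7-methoxy-3,4-dihydro-2H-chromen-3-ol | COc1cc(CCc2cccc(OCc3ccccc3)c2)c2c(c1)O[C@H](c1cc(OC)c(OCc3ccccc3)c(OC)c1)[C@@H](O)C2 | intermediate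
17 | (2R,3S)-2-(4-hydroxy-3,5-dimethoxyphenyl)-5-[2-(3-hydroxyphenyl)ethyl]-7-methoxy-3,4-dihydro-2H-chromen-3-ol | COc1cc(CCc2cccc(O)c2)c2c(c1)O[C@H](c1cc(OC)c(O)c(OC)c1)[C@@H](O)C2 | target

**Step count and risks**

Total steps: 12. Longest linear sequence: 10 steps (steps 1, 2, 3, 4, 7, 8, 9, 10, 11, 12).

Steps most likely to fail:

Step 9. The singly activated, aryl-conjugated enone may accept hydride too slowly, so that acid cleavage of the electron-rich benzyl ether or acid-mediated ring opening at C2–O1 of the product erodes conversion and enantiopurity; the ion pair may also discriminate the two oxocarbenium faces poorly. The fallback uses known chemistry and sets out from aldehyde 11. Knoevenagel condensation with tert-butyl acetoacetate (TiCl4, pyridine, THF, 0 °C → rt) should give the doubly activated alkene tert-butyl 2-acetyl-3-(2-{[4-(benzyloxy)-3,5-dimethoxyphenyl]methoxy}-6-{2-[3-(benzyloxy)phenyl]ethyl}-4-methoxyphenyl)prop-2-enoate F1 as an E/Z mixture. This is the established acceptor class for the achiral Lewis-acid hydride-transfer cyclisation of ortho-vinylaryl benzyl ethers, and Sc(OTf)3 (10 mol%, ClCH2CH2Cl, 80 °C) should close it to racemic tert-butyl 3-acetyl-2-[4-(benzyloxy)-3,5-dimethoxyphenyl]-5-{2-[3-(benzyloxy)phenyl]ethyl}-7-methoxy-3,4-dihydro-2H-chromene-3-carboxylate F2. TFA in CH2Cl2 should then remove the tert-butyl group, decarboxylate the keto acid and equilibrate C3 to the racemic trans ketone rac-1-[(2S*,3S*)-2-[4-(benzyloxy)-3,5-dimethoxyphenyl]-5-{2-[3-(benzyloxy)phenyl]ethyl}-7-methoxy-3,4-dihydro-2H-chromen-3-yl]ethan-1-one F3. Preparative chromatography on a chiral stationary phase (supercritical CO2/MeOH, amylose tris(3,5-dimethylphenylcarbamate)) separates the enantiomers; the (2S,3S) enantiomer is ketone 14, where the route is rejoined.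

Step 10. Oxygen insertion at the hindered, beta-oxygenated secondary centre may be slow, and the peracid may meanwhile oxidise the electron-rich rings. The fallback replaces the peracid oxidation by a Hock-type carbon-to-oxygen rearrangement and sets out from ketone 14. MeLi with CeCl3 (THF, −78 °C) should give the tertiary carbinol 2-[(2S,3S)-2-[4-(benzyloxy)-3,5-dimethoxyphenyl]-5-{2-[3-(benzyloxy)phenyl]ethyl}-7-methoxy-3,4-dihydro-2H-chromen-3-yl]propan-2-ol F4. Perhydrolysis (50% H2O2, cat. H2SO4, Et2O, 0 °C) should convert it into the tertiary hydroperoxide (2S,3S)-2-[4-(benzyloxy)-3,5-dimethoxyphenyl]-5-{2-[3-(benzyloxy)phenyl]ethyl}-3-(2-hydroperoxypropan-2-yl)-7-methoxy-3,4-dihydro-2H-chromene F5. BF3·OEt2 (CH2Cl2, −40 °C) should then trigger migration of the secondary C3 from carbon to oxygen, with retention and in preference to methyl; aqueous work-up releases acetone and gives alcohol 16, where the route is rejoined (step 11 is then not needed).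

Step 2. Hydrogenolysis of the aryl benzyl ether may accompany alkene reduction, or the reduction may stall on the moderated catalyst. The fallback changes the protecting-group order and sets out from stilbene 3. Unmoderated hydrogenation (H2, 10% Pd/C, EtOAc/MeOH, rt) should reduce the alkene and cleave the benzyl ether together to give 3-[2-(3,5-dimethoxyphenyl)ethyl]phenol F6. Re-benzylation (BnBr, K2CO3, DMF, 60 °C) returns to bibenzyl 4, where the route is rejoined.

**Further compounds**

F1 | step 9 | tert-butyl 2-acetyl-3-(2-{[4-(benzyloxy)-3,5-dimethoxyphenyl]methoxy}-6-{2-[3-(benzyloxy)phenyl]ethyl}-4-methoxyphenyl)prop-2-enoate (E/Z mixture) | COc1cc(OCc2cc(OC)c(OCc3ccccc3)c(OC)c2)c(C=C(C(C)=O)C(=O)OC(C)(C)C)c(CCc2cccc(OCc3ccccc3)c2)c1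
F2 | step 9 | tert-butyl 3-acetyl-2-[4-(benzyloxy)-3,5-dimethoxyphenyl]-5-{2-[3-(benzyloxy)phenyl]ethyl}-7-methoxy-3,4-dihydro-2H-chromene-3-carboxylate (racemic, both C3 epimers) | COc1cc(CCc2cccc(OCc3ccccc3)c2)c2c(c1)OC(c1cc(OC)c(OCc3ccccc3)c(OC)c1)C(C(C)=O)(C(=O)OC(C)(C)C)C2
F3 | step 9 | rac-1-[(2S*,3S*)-2-[4-(benzyloxy)-3,5-dimethoxyphenyl]-5-{2-[3-(benzyloxy)phenyl]ethyl}-7-methoxy-3,4-dihydro-2H-chromen-3-yl]ethan-1-one (racemic trans ketone) | COc1cc(CCc2cccc(OCc3ccccc3)c2)c2c(c1)OC(c1cc(OC)c(OCc3ccccc3)c(OC)c1)C(C(C)=O)C2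
F4 | step 10 | 2-[(2S,3S)-2-[4-(benzyloxy)-3,5-dimethoxyphenyl]-5-{2-[3-(benzyloxy)phenyl]ethyl}-7-methoxy-3,4-dihydro-2H-chromen-3-yl]propan-2-ol | COc1cc(CCc2cccc(OCc3ccccc3)c2)c2c(c1)O[C@H](c1cc(OC)c(OCc3ccccc3)c(OC)c1)[C@@H](C(C)(C)O)C2
F5 | step 10 | (2S,3S)-2-[4-(benzyloxy)-3,5-dimethoxyphenyl]-5-{2-[3-(benzyloxy)phenyl]ethyl}-3-(2-hydroperoxypropan-2-yl)-7-methoxy-3,4-dihydro-2H-chromene | COc1cc(CCc2cccc(OCc3ccccc3)c2)c2c(c1)O[C@H](c1cc(OC)c(OCc3ccccc3)c(OC)c1)[C@@H](C(C)(C)OO)C2
F6 | step 2 | 3-[2-(3,5-dimethoxyphenyl)ethyl]phenol | COc1cc(CCc2cccc(O)c2)cc(OC)c1
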